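**Plan**
- Retrosynthetic cuts: the two gallate ester C–O bonds, then the aryl ether bond O1–C8a of the upper ring C, then the interflavan bond C4–C8, then the upper C4–C4a bond.
- Enabling feature: in the upper unit O1 joins the benzylic carbinol carbon C2 to arene carbon C8a of ring A, which lies ortho to C4. The chain C2–C3–C4 with ring B on C2 has the carbon skeleton and threo heteroatom pattern of droxidopa, whose carboxyl carbon becomes C4.
- Forward order: droxidopa is turned into a protected 3-arylglyceraldehyde; ring A is added to C4 as an ortho-bromoaryl Grignard reagent; the epicatechin unit is joined to C4 by Friedel–Crafts alkylation; ring C then closes by copper-catalysed O-arylation; deallylation, galloylation and hydrogenolysis finish.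
- Stereochemistry: upper C2 and C3 come from droxidopa (nitrogen replaced by oxygen with retention), upper C4 from 1,2-induction in the benzylic cation, lower C2 and C3 from (−)-epicatechin.

Key step: step 15

Remark: the two C4 epimers of carbinol 16 are used together because C4 is ionised in step 13; O3 carries an allyl ether instead of a silyl ether because it is small and cannot migrate to O2; 3,4,5-tris(benzyloxy)benzoic acid (25) is taken as a purchased compound.

**Step 1**
Reactants: 1 droxidopa, (2S,3R)-2-amino-3-(3,4-dihydroxyphenyl)-3-hydroxypropanoic acid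
Product: 2 N-Boc-droxidopa, (2S,3R)-2-[(tert-butoxycarbonyl)amino]-3-(3,4-dihydroxyphenyl)-3-hydroxypropanoic acid
Conditions: Boc2O, NaHCO3, 1,4-dioxane/H2O, 0 °C → rt, Ar; then 1 M HCl to pH 3
Reagents that add atoms: di-tert-butyl dicarbonate, CC(C)(C)OC(=O)OC(=O)OC(C)(C)C
Why: Carbamate formation on the α-amino group under aqueous hydrogencarbonate is a standard amino acid protection that touches neither the catechol nor the two stereocentres and masks nitrogen for the alkylation that follows.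

**Step 2**
Reactants: 2 N-Boc-droxidopa
Product: 3 benzyl (2S,3R)-3-[3,4-bis(benzyloxy)phenyl]-2-[(tert-butoxycarbonyl)amino]-3-hydroxypropanoate
Conditions: BnBr (3.3 equiv), K2CO3, DMF, rt
Reagents that add atoms: benzyl bromide, BrCc1ccccc1
Why: Williamson alkylation with carbonate base benzylates the two phenols and the carboxylate but not the secondary benzylic alcohol or the carbamate nitrogen, so the catechol is shielded from nitrous acid in step 5.

**Step 3**
Reactants: 3 benzyl (2S,3R)-3-[3,4-bis(benzyloxy)phenyl]-2-[(tert-butoxycarbonyl)amino]-3-hydroxypropanoate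
Product: 5 benzyl (2S,3R)-2-amino-3-[3,4-bis(benzyloxy)phenyl]-3-[(tert-butyldimethylsilyl)oxy]propanoate, via silyl carbamate 4 (not isolated)
Conditions: TBSOTf (3 equiv), 2,6-lutidine, CH2Cl2, 0 °C → rt; then MeOH, rt
Reagents that add atoms: tert-butyldimethylsilyl triflate, CC(C)(C)[Si](C)(C)OS(=O)(=O)C(F)(F)F
Why: The silyl triflate silylates the benzylic hydroxyl and at the same time turns the tert-butyl carbamate into a silyl carbamate with loss of 2-methylpropene, which methanol cleaves to the free amine, a known silyl triflate carbamate cleavage that spares benzyl ethers and esters.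

**Step 4**
Reactants: 5 benzyl (2S,3R)-2-amino-3-[3,4-bis(benzyloxy)phenyl]-3-[(tert-butyldimethylsilyl)oxy]propanoate
Product: 6 (2S,3R)-2-amino-3-[3,4-bis(benzyloxy)phenyl]-3-[(tert-butyldimethylsilyl)oxy]propanoic acid
Conditions: LiOH, THF/H2O, 0 °C; then 1 M HCl to pH 6
Reagents that add atoms: lithium hydroxide, [Li+].[OH-]
Why: Saponification of the benzyl ester at 0 °C frees the carboxylate needed as neighbouring group in step 5, and the silyl ether on the β-oxygen rules out retro-aldol cleavage.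

**Step 5**
Reactants: 6 (2S,3R)-2-amino-3-[3,4-bis(benzyloxy)phenyl]-3-[(tert-butyldimethylsilyl)oxy]propanoic acid
Product: 9 (2S,3R)-3-[3,4-bis(benzyloxy)phenyl]-3-[(tert-butyldimethylsilyl)oxy]-2-hydroxypropanoic acid, via diazonium carboxylate 7 (not isolated), via alpha-lactone 8 (not isolated)
Conditions: NaNO2, 0.5 M aq. H2SO4, THF, 0 °C → rt
Reagents that add atoms: water, O
Why: Nitrous acid deamination of an α-amino acid runs by double inversion (the carboxylate displaces nitrogen to give the α-lactone, water then opens it at the same carbon), so oxygen should replace nitrogen with net retention and the future C3 keeps the configuration of droxidopa.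

**Step 6**
Reactants: 9 (2S,3R)-3-[3,4-bis(benzyloxy)phenyl]-3-[(tert-butyldimethylsilyl)oxy]-2-hydroxypropanoic acid
Product: 10 prop-2-en-1-yl (2S,3R)-3-[3,4-bis(benzyloxy)phenyl]-3-[(tert-butyldimethylsilyl)oxy]-2-(prop-2-en-1-yloxy)propanoate
Conditions: allyl bromide (excess), Ag2O, 4 Å MS, Et2O/DMF, rt, dark
Reagents that add atoms: allyl bromide, C=CCBr
Why: Silver oxide-mediated O-alkylation allylates the carboxylic acid and the α-hydroxyl without a soluble base, so the α-stereocentre should not epimerise and the silyl group should not migrate.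

**Step 7**
Reactants: 10 prop-2-en-1-yl (2S,3R)-3-[3,4-bis(benzyloxy)phenyl]-3-[(tert-butyldimethylsilyl)oxy]-2-(prop-2-en-1-yloxy)propanoate
Product: 11 (2S,3R)-3-[3,4-bis(benzyloxy)phenyl]-3-[(tert-butyldimethylsilyl)oxy]-2-(prop-2-en-1-yloxy)propanal
Conditions: i-Bu2AlH (1.1 equiv), CH2Cl2, −78 °C; then MeOH, aqueous work-up
Reagents that add atoms: none
Why: Partial reduction of an α-alkoxy ester by the aluminium hydride at −78 °C stops at the chelated hemiacetal aluminate, which should release the aldehyde only on work-up.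

**Step 8**
Reactants: 12 5-bromoresorcinol (5-bromobenzene-1,3-diol)
Product: 13 1,3-bis(benzyloxy)-5-bromobenzene
Conditions: BnBr (2.2 equiv), K2CO3, DMF, rt
Reagents that add atoms: benzyl bromide, BrCc1ccccc1
Why: Williamson etherification of both phenols is routine and leaves the aryl bromide untouched.

**Step 9**
Reactants: 13 1,3-bis(benzyloxy)-5-bromobenzene
Product: 14 1,5-bis(benzyloxy)-3-bromo-2-iodobenzene
Conditions: NIS, CF3CO2H (cat.), MeCN, 0 °C → rt
Reagents that add atoms: N-iodosuccinimide, O=C1CCC(=O)N1I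
Why: Electrophilic aromatic iodination should go to the carbon between bromine and one benzyloxy group, which is para to the other benzyloxy group, because the position between the two ethers is the most crowded, the usual outcome for 5-substituted resorcinol diethers.

**Step 10**
Reactants: 14 1,5-bis(benzyloxy)-3-bromo-2-iodobenzene; 11 (2S,3R)-3-[3,4-bis(benzyloxy)phenyl]-3-[(tert-butyldimethylsilyl)oxy]-2-(prop-2-en-1-yloxy)propanal
Product: 16 (2R,3R)-3-[3,4-bis(benzyloxy)phenyl]-1-[2,4-bis(benzyloxy)-6-bromophenyl]-3-[(tert-butyldimethylsilyl)oxy]-2-(prop-2-en-1-yloxy)propan-1-ol (both C1 epimers; C1 is the future C4), via arylmagnesium chloride 15 (not isolated)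
Conditions: 14, i-PrMgCl·LiCl, THF, −40 °C; then 11, −40 → −20 °C; aq. NH4Cl
Reagents that add atoms: none
Why: Iodine–magnesium exchange is far faster than bromine–magnesium exchange, so the ortho-bromoaryl Grignard reagent should form selectively at −40 °C, below the temperature of aryne formation, and add to the aldehyde (Grignard 1,2-addition); the configuration of the new carbinol carbon is of no account because it is ionised in step 13.

**Step 11**
Reactants: 17 (−)-epicatechin
Product: 18 5,7,3',4'-tetra-O-benzyl-(−)-epicatechin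
Conditions: BnBr (4.4 equiv), K2CO3, DMF, 0 °C → rt
Reagents that add atoms: benzyl bromide, BrCc1ccccc1
Why: Williamson etherification with carbonate base benzylates the four phenols and leaves the secondary 3-hydroxyl free, the established entry to protected epicatechin.

**Step 12**
Reactants: 18 5,7,3',4'-tetra-O-benzyl-(−)-epicatechin
Product: 19 3-O-allyl-5,7,3',4'-tetra-O-benzyl-(−)-epicatechin
Conditions: NaH, allyl bromide, Bu4NI (cat.), DMF, 0 °C → rt
Reagents that add atoms: allyl bromide, C=CCBr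
Why: Williamson etherification through the sodium alkoxide is safe here because no free phenol is left that could open ring C and epimerise C2.

**Step 13**
Reactants: 16 carbinol (both C1 epimers); 19 3-O-allyl-5,7,3',4'-tetra-O-benzyl-(−)-epicatechin
Product: 20 (1R,2R,3S)-3-[3-O-allyl-5,7,3',4'-tetra-O-benzyl-(−)-epicatechin-8-yl]-1-[3,4-bis(benzyloxy)phenyl]-3-[2,4-bis(benzyloxy)-6-bromophenyl]-1-[(tert-butyldimethylsilyl)oxy]-2-(prop-2-en-1-yloxy)propane
Conditions: 19 (3 equiv), TMSOTf (0.3 equiv), 4 Å MS, CH2Cl2, −78 → −40 °C; Et3N quench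
Reagents that add atoms: none
Why: Friedel–Crafts alkylation of SN1 type: the acid ionises the carbinol to a 2,4-dialkoxy-6-bromobenzyl cation (far more stabilised than a cation at the silylated C2), the phloroglucinol-type ring A of 19 captures it at C8 as in flavan-4-yl couplings, and the new C4 stereocentre should be set by 1,2-induction from C3, because allylic 1,3-strain with the ortho substituents holds C3–H in the cation plane and the arene then enters past the small allyloxy group, away from the bulky silyloxy(aryl)methyl branch, which gives the 3,4-relationship that becomes trans on ring C.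

**Step 14**
Reactants: 20 triarylpropane silyl ether
Product: 21 (1R,2R,3S)-3-[3-O-allyl-5,7,3',4'-tetra-O-benzyl-(−)-epicatechin-8-yl]-1-[3,4-bis(benzyloxy)phenyl]-3-[2,4-bis(benzyloxy)-6-bromophenyl]-2-(prop-2-en-1-yloxy)propan-1-ol
Conditions: Bu4NF, THF, 0 °C → rt; aq. NH4Cl
Reagents that add atoms: none
Why: Fluoride-mediated desilylation frees only the C2 hydroxyl, since allyl ethers, benzyl ethers and the aryl bromide are inert to the fluoride.

**Step 15**
Reactants: 21 open-chain 2-hydroxy-3-allyloxy-4-(2-bromoaryl)-4-(epicatechin-8-yl) triarylpropane (flavan numbering)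
Product: 22 3,3'-di-O-allyl-octa-O-benzylprocyanidin B2 [3-O-allyl-5,7,3',4'-tetra-O-benzylepicatechin-(4β→8)-3-O-allyl-5,7,3',4'-tetra-O-benzylepicatechin]
Conditions: CuI (20 mol%), 1,10-phenanthroline (40 mol%), Cs2CO3 (2 equiv), toluene, 110 °C, Ar
Reagents that add atoms: none
Why: Cs2CO3 converts the free C2 hydroxyl into a phenanthroline-ligated monovalent copper alkoxide, the C8a–Br bond of ring A adds oxidatively to give a trivalent copper aryl alkoxide, and C–O reductive elimination forms the O1–C8a bond. The closest known reaction type is the copper-catalysed intramolecular O-arylation of secondary alcohols by tethered aryl bromides that gives chromans (Ullmann-type etherification). Ring C closes in the six-membered mode, the oxygen on C2 reaching C8a across the chain C2–C3–C4–C4a, which is the only ring size open to it. No stereocentre is created: C2 keeps its configuration because the C2–O bond is never broken, and C3, C4 and the lower unit are spectators under carbonate base. The step needs selectivity for O2 and for ring size six, and this is secured by the allyl ether on O3, which unlike a silyl ether cannot migrate to the neighbouring alkoxide, so the five-membered closure from O3 onto C8a is excluded, while the lower 3-oxygen is allylated as well. The single aryl bromide sits ortho to C4, so no other C–O coupling site exists.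

**Step 16**
Reactants: 22 3,3'-di-O-allyl-octa-O-benzylprocyanidin B2
Product: 24 5,7,3',4'-tetra-O-benzylepicatechin-(4β→8)-5,7,3',4'-tetra-O-benzylepicatechin (octa-O-benzylprocyanidin B2), via bis(prop-1-enyl) ether 23 (not isolated)
Conditions: [Ir(cod)(PMePh2)2]PF6 (5 mol%, activated with H2, then Ar), THF, rt; then 0.5 M aq. HCl, THF, rt
Reagents that add atoms: none
Why: Iridium-catalysed isomerisation of allyl ethers to prop-1-enyl ethers followed by mild acid hydrolysis of the enol ethers is the standard allyl ether removal in the presence of benzyl ethers, and no aryl halide is left that could interfere.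

**Step 17**
Reactants: 24 octa-O-benzylprocyanidin B2; 25 3,4,5-tris(benzyloxy)benzoic acid
Product: 26 3,3'-bis-O-[3,4,5-tris(benzyloxy)benzoyl]-octa-O-benzylprocyanidin B2
Conditions: 25 (3 equiv), EDC·HCl, DMAP, CH2Cl2, rt → 40 °C
Reagents that add atoms: none
Why: Steglich esterification with carbodiimide and DMAP acylates both hindered secondary 3-hydroxyls, as is usual for flavan-3-ol gallates, without touching C2 or C4.

**Step 18**
Reactants: 26 tetradeca-O-benzyl 3,3'-di-O-galloylprocyanidin B2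
Product: 27 3,3'-di-O-galloylprocyanidin B2 (target)
Conditions: H2 (1 atm), Pd(OH)2/C, THF/MeOH/H2O, rt
Reagents that add atoms: none
Why: Hydrogenolysis of the fourteen benzyl ethers over palladium hydroxide on carbon under neutral conditions should leave the gallate esters, the ring C ethers and the interflavan bond intact.

**Compound list**
1 | droxidopa, (2S,3R)-2-amino-3-(3,4-dihydroxyphenyl)-3-hydroxypropanoic acid | N[C@@H]([C@H](O)c1ccc(O)c(O)c1)C(=O)O | starting material
2 | N-Boc-droxidopa | CC(C)(C)OC(=O)N[C@@H]([C@H](O)c1ccc(O)c(O)c1)C(=O)O | intermediate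
3 | benzyl (2S,3R)-3-[3,4-bis(benzyloxy)phenyl]-2-[(tert-butoxycarbonyl)amino]-3-hydroxypropanoate | CC(C)(C)OC(=O)N[C@@H]([C@H](O)c1ccc(OCc2ccccc2)c(OCc2ccccc2)c1)C(=O)OCc1ccccc1 | intermediate
4 | benzyl (2S,3R)-3-[3,4-bis(benzyloxy)phenyl]-3-[(tert-butyldimethylsilyl)oxy]-2-{[(tert-butyldimethylsilyl)oxycarbonyl]amino}propanoate (silyl carbamate) | CC(C)(C)[Si](C)(C)OC(=O)N[C@@H]([C@H](O[Si](C)(C)C(C)(C)C)c1ccc(OCc2ccccc2)c(OCc2ccccc2)c1)C(=O)OCc1ccccc1 | intermediate (not isolated)
5 | benzyl (2S,3R)-2-amino-3-[3,4-bis(benzyloxy)phenyl]-3-[(tert-butyldimethylsilyl)oxy]propanoate | N[C@@H]([C@H](O[Si](C)(C)C(C)(C)C)c1ccc(OCc2ccccc2)c(OCc2ccccc2)c1)C(=O)OCc1ccccc1 | intermediate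
6 | (2S,3R)-2-amino-3-[3,4-bis(benzyloxy)phenyl]-3-[(tert-butyldimethylsilyl)oxy]propanoic acid | N[C@@H]([C@H](O[Si](C)(C)C(C)(C)C)c1ccc(OCc2ccccc2)c(OCc2ccccc2)c1)C(=O)O | intermediate
7 | (2S,3R)-3-[3,4-bis(benzyloxy)phenyl]-3-[(tert-butyldimethylsilyl)oxy]-2-diazoniopropanoate (diazonium carboxylate) | N#[N+][C@@H]([C@H](O[Si](C)(C)C(C)(C)C)c1ccc(OCc2ccccc2)c(OCc2ccccc2)c1)C(=O)[O-] | intermediate (not isolated)
8 | (3R)-3-{(R)-[3,4-bis(benzyloxy)phenyl][(tert-butyldimethylsilyl)oxy]methyl}oxiran-2-one (alpha-lactone) | O=C1O[C@@H]1[C@H](O[Si](C)(C)C(C)(C)C)c1ccc(OCc2ccccc2)c(OCc2ccccc2)c1 | intermediate (not isolated)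
9 | (2S,3R)-3-[3,4-bis(benzyloxy)phenyl]-3-[(tert-butyldimethylsilyl)oxy]-2-hydroxypropanoic acid | O[C@@H]([C@H](O[Si](C)(C)C(C)(C)C)c1ccc(OCc2ccccc2)c(OCc2ccccc2)c1)C(=O)O | intermediate
10 | prop-2-en-1-yl (2S,3R)-3-[3,4-bis(benzyloxy)phenyl]-3-[(tert-butyldimethylsilyl)oxy]-2-(prop-2-en-1-yloxy)propanoate | C=CCO[C@@H]([C@H](O[Si](C)(C)C(C)(C)C)c1ccc(OCc2ccccc2)c(OCc2ccccc2)c1)C(=O)OCC=C | intermediate
11 | (2S,3R)-3-[3,4-bis(benzyloxy)phenyl]-3-[(tert-butyldimethylsilyl)oxy]-2-(prop-2-en-1-yloxy)propanal | C=CCO[C@@H]([C@H](O[Si](C)(C)C(C)(C)C)c1ccc(OCc2ccccc2)c(OCc2ccccc2)c1)C=O | intermediate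
12 | 5-bromoresorcinol | Oc1cc(O)cc(Br)c1 | starting material
13 | 1,3-bis(benzyloxy)-5-bromobenzene | Brc1cc(OCc2ccccc2)cc(OCc2ccccc2)c1 | intermediate
14 | 1,5-bis(benzyloxy)-3-bromo-2-iodobenzene | Brc1cc(OCc2ccccc2)cc(OCc2ccccc2)c1I | intermediate
15 | [2,4-bis(benzyloxy)-6-bromophenyl]magnesium chloride (as its LiCl complex) | Cl[Mg]c1c(Br)cc(OCc2ccccc2)cc1OCc1ccccc1 | intermediate (not isolated)
16 | (2R,3R)-3-[3,4-bis(benzyloxy)phenyl]-1-[2,4-bis(benzyloxy)-6-bromophenyl]-3-[(tert-butyldimethylsilyl)oxy]-2-(prop-2-en-1-yloxy)propan-1-ol, C1 epimers | C=CCO[C@@H]([C@H](O[Si](C)(C)C(C)(C)C)c1ccc(OCc2ccccc2)c(OCc2ccccc2)c1)C(O)c1c(OCc2ccccc2)cc(OCc2ccccc2)cc1Br | intermediate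
17 | (−)-epicatechin | Oc1cc(O)c2c(c1)O[C@H](c1ccc(O)c(O)c1)[C@H](O)C2 | starting material
18 | 5,7,3',4'-tetra-O-benzyl-(−)-epicatechin | O(Cc1ccccc1)c1cc(OCc3ccccc3)c2c(c1)O[C@H](c1ccc(OCc3ccccc3)c(OCc3ccccc3)c1)[C@H](O)C2 | intermediate
19 | 3-O-allyl-5,7,3',4'-tetra-O-benzyl-(−)-epicatechin | O(Cc1ccccc1)c1cc(OCc3ccccc3)c2c(c1)O[C@H](c1ccc(OCc3ccccc3)c(OCc3ccccc3)c1)[C@H](OCC=C)C2 | intermediate
20 | (1R,2R,3S)-triarylpropane with O2 silylated and O3 allylated (product of step 13) | C=CCO[C@@H]([C@H](O[Si](C)(C)C(C)(C)C)c1ccc(OCc2ccccc2)c(OCc2ccccc2)c1)[C@@H](c1c(OCc2ccccc2)cc(OCc2ccccc2)c2c1O[C@H](c1ccc(OCc3ccccc3)c(OCc3ccccc3)c1)[C@H](OCC=C)C2)c1c(OCc2ccccc2)cc(OCc2ccccc2)cc1Br | intermediate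
21 | (1R,2R,3S)-triarylpropan-1-ol with free C2 hydroxyl (flavan numbering), precursor of the key step | C=CCO[C@@H]([C@H](O)c1ccc(OCc2ccccc2)c(OCc2ccccc2)c1)[C@@H](c1c(OCc2ccccc2)cc(OCc2ccccc2)c2c1O[C@H](c1ccc(OCc3ccccc3)c(OCc3ccccc3)c1)[C@H](OCC=C)C2)c1c(OCc2ccccc2)cc(OCc2ccccc2)cc1Br | intermediate
22 | 3,3'-di-O-allyl-octa-O-benzylprocyanidin B2, product of the key step | C=CCO[C@@H]1[C@@H](c2c(OCc3ccccc3)cc(OCc3ccccc3)c3c2O[C@H](c2ccc(OCc4ccccc4)c(OCc4ccccc4)c2)[C@H](OCC=C)C3)c2c(OCc3ccccc3)cc(OCc3ccccc3)cc2O[C@@H]1c1ccc(OCc2ccccc2)c(OCc2ccccc2)c1 | intermediate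
23 | 3,3'-bis-O-[(E)-prop-1-enyl]-octa-O-benzylprocyanidin B2 | C/C=C/O[C@@H]1[C@@H](c2c(OCc3ccccc3)cc(OCc3ccccc3)c3c2O[C@H](c2ccc(OCc4ccccc4)c(OCc4ccccc4)c2)[C@H](O/C=C/C)C3)c2c(OCc3ccccc3)cc(OCc3ccccc3)cc2O[C@@H]1c1ccc(OCc2ccccc2)c(OCc2ccccc2)c1 | intermediate (not isolated)
24 | octa-O-benzylprocyanidin B2 (3,3'-diol) | O[C@@H]1[C@@H](c2c(OCc3ccccc3)cc(OCc3ccccc3)c3c2O[C@H](c2ccc(OCc4ccccc4)c(OCc4ccccc4)c2)[C@H](O)C3)c2c(OCc3ccccc3)cc(OCc3ccccc3)cc2O[C@@H]1c1ccc(OCc2ccccc2)c(OCc2ccccc2)c1 | intermediate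
25 | 3,4,5-tris(benzyloxy)benzoic acid | OC(=O)c1cc(OCc2ccccc2)c(OCc2ccccc2)c(OCc2ccccc2)c1 | starting material
26 | 3,3'-bis-O-[3,4,5-tris(benzyloxy)benzoyl]-octa-O-benzylprocyanidin B2 | O=C(O[C@@H]1[C@@H](c2c(OCc3ccccc3)cc(OCc3ccccc3)c3c2O[C@H](c2ccc(OCc4ccccc4)c(OCc4ccccc4)c2)[C@H](OC(=O)c2cc(OCc4ccccc4)c(OCc4ccccc4)c(OCc4ccccc4)c2)C3)c2c(OCc3ccccc3)cc(OCc3ccccc3)cc2O[C@@H]1c1ccc(OCc2ccccc2)c(OCc2ccccc2)c1)c1cc(OCc2ccccc2)c(OCc2ccccc2)c(OCc2ccccc2)c1 | intermediate
27 | 3,3'-di-O-galloylprocyanidin B2 | O=C(O[C@@H]1[C@@H](c2c(O)cc(O)c3c2O[C@H](c2ccc(O)c(O)c2)[C@H](OC(=O)c2cc(O)c(O)c(O)c2)C3)c2c(O)cc(O)cc2O[C@@H]1c1ccc(O)c(O)c1)c1cc(O)c(O)c(O)c1 | target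

**Step count**
Total: 18 steps. Longest linear sequence: 14 steps (steps 1–7, 10, 13–18, from droxidopa).

**Steps most likely to fail**

Step 13. The facial selectivity at the cationic C4 may be poor or the reverse of that expected, and ring B may capture the cation internally (indane closure). The fallback sets out from 16 and delivers hydride instead of the arene to C4. Dess–Martin periodinane in CH2Cl2 should oxidise 16 to the (2S,3R)-configured aryl ketone F1. NBS in CH2Cl2 at −78 °C should brominate 19 at C8 to give 3-O-allyl-5,7,3',4'-tetra-O-benzyl-8-bromo-(−)-epicatechin F2. Bromine–lithium exchange on F2 (t-BuLi, THF, −78 °C) and addition to F1 should give the tertiary diaryl carbinol F3. Ionic hydrogenation (Et3SiH, CF3CO2H, CH2Cl2, −78 °C) reduces its diaryl cation; because the incoming group is now hydride, the same facial bias that misdirected the arene should give the opposite, wanted configuration at C4. The route is rejoined at 20.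

Step 15. The closure may be slow, or hydrodebromination may take over, because the alkoxide and the bromide are flanked by the crowded diarylmethine. The fallback sets out from 16 and closes ring C before the interflavan bond is made. PPTS in MeOH should exchange the ionisable C4 hydroxyl for methoxyl to give the C4 methyl ether F4. Bu4NF should free the C2 hydroxyl to give the bromo alcohol F5. The same CuI/1,10-phenanthroline/Cs2CO3 closure on this much less crowded substrate should give 3-O-allyl-5,7,3',4'-tetra-O-benzyl-4-methoxy-(−)-epicatechin F6. TMSOTf-mediated coupling of F6 with 19 at −78 °C, where the ring directs the arene trans to O3, leads to 22.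

Step 5. The electron-rich aryl group may migrate to the diazonium carbon, configuration may be lost, or the silyl ether may hydrolyse in the aqueous acid. The fallback sets out from amino ester 5 and avoids a cationic deamination. Isoamyl nitrite with catalytic AcOH in CHCl3 at reflux should give the α-diazo ester F7. Dimethyldioxirane in acetone at 0 °C should oxidise it to the α-keto ester F8. LiBH(s-Bu)3 in THF at −78 °C should reduce the ketone under non-chelation control, hydride entering anti to the silyloxy group, to give the syn hydroxy ester F9. LiOH in THF/H2O then gives 9.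

**Further compounds**
F1 | step 13 | (2S,3R)-3-[3,4-bis(benzyloxy)phenyl]-1-[2,4-bis(benzyloxy)-6-bromophenyl]-3-[(tert-butyldimethylsilyl)oxy]-2-(prop-2-en-1-yloxy)propan-1-one | C=CCO[C@@H]([C@H](O[Si](C)(C)C(C)(C)C)c1ccc(OCc2ccccc2)c(OCc2ccccc2)c1)C(=O)c1c(OCc2ccccc2)cc(OCc2ccccc2)cc1Br
F2 | step 13 | 3-O-allyl-5,7,3',4'-tetra-O-benzyl-8-bromo-(−)-epicatechin | Brc1c(OCc2ccccc2)cc(OCc2ccccc2)c2c1O[C@H](c1ccc(OCc3ccccc3)c(OCc3ccccc3)c1)[C@H](OCC=C)C2
F3 | step 13 | (2S,3R)-1-[3-O-allyl-5,7,3',4'-tetra-O-benzyl-(−)-epicatechin-8-yl]-3-[3,4-bis(benzyloxy)phenyl]-1-[2,4-bis(benzyloxy)-6-bromophenyl]-3-[(tert-butyldimethylsilyl)oxy]-2-(prop-2-en-1-yloxy)propan-1-ol, C1 epimers | C=CCO[C@@H]([C@H](O[Si](C)(C)C(C)(C)C)c1ccc(OCc2ccccc2)c(OCc2ccccc2)c1)C(O)(c1c(OCc2ccccc2)cc(OCc2ccccc2)c2c1O[C@H](c1ccc(OCc3ccccc3)c(OCc3ccccc3)c1)[C@H](OCC=C)C2)c1c(OCc2ccccc2)cc(OCc2ccccc2)cc1Br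
F4 | step 15 | (1R,2R)-1-[3,4-bis(benzyloxy)phenyl]-3-[2,4-bis(benzyloxy)-6-bromophenyl]-1-[(tert-butyldimethylsilyl)oxy]-3-methoxy-2-(prop-2-en-1-yloxy)propane, C3 epimers | C=CCO[C@@H]([C@H](O[Si](C)(C)C(C)(C)C)c1ccc(OCc2ccccc2)c(OCc2ccccc2)c1)C(OC)c1c(OCc2ccccc2)cc(OCc2ccccc2)cc1Br
F5 | step 15 | (1R,2S)-1-[3,4-bis(benzyloxy)phenyl]-3-[2,4-bis(benzyloxy)-6-bromophenyl]-3-methoxy-2-(prop-2-en-1-yloxy)propan-1-ol, C3 epimers | C=CCO[C@@H]([C@H](O)c1ccc(OCc2ccccc2)c(OCc2ccccc2)c1)C(OC)c1c(OCc2ccccc2)cc(OCc2ccccc2)cc1Br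
F6 | step 15 | 3-O-allyl-5,7,3',4'-tetra-O-benzyl-4-methoxy-(−)-epicatechin, C4 epimers | C=CCO[C@@H]1C(OC)c2c(OCc3ccccc3)cc(OCc3ccccc3)cc2O[C@@H]1c1ccc(OCc2ccccc2)c(OCc2ccccc2)c1
F7 | step 5 | benzyl (3R)-3-[3,4-bis(benzyloxy)phenyl]-3-[(tert-butyldimethylsilyl)oxy]-2-diazopropanoate | [N-]=[N+]=C([C@H](O[Si](C)(C)C(C)(C)C)c1ccc(OCc2ccccc2)c(OCc2ccccc2)c1)C(=O)OCc1ccccc1
F8 | step 5 | benzyl (3R)-3-[3,4-bis(benzyloxy)phenyl]-3-[(tert-butyldimethylsilyl)oxy]-2-oxopropanoate | O=C([C@H](O[Si](C)(C)C(C)(C)C)c1ccc(OCc2ccccc2)c(OCc2ccccc2)c1)C(=O)OCc1ccccc1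
F9 | step 5 | benzyl (2S,3R)-3-[3,4-bis(benzyloxy)phenyl]-3-[(tert-butyldimethylsilyl)oxy]-2-hydroxypropanoate | O[C@@H]([C@H](O[Si](C)(C)C(C)(C)C)c1ccc(OCc2ccccc2)c(OCc2ccccc2)c1)C(=O)OCc1ccccc1
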